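**Retrosynthetic overview**
1. Benzofuran numbering is used for the target (O1, C2, C3, C3a, C4–C7, C7a). Target 20 comes from its tertiary TBS ether 19, whose ring A is cut at C3a–C4 and C6–C7 into 2,2-diprenylmalonyl dichloride 5 (C4–C5–C6) and the furanyl silyl dienol ether 17 (C3a–C7a–C7), a [3+3] double C-acylation.
2. The strategy rests on this feature: C5 with its two prenyl groups and the C4/C6 carbonyls is a diprenylmalonyl unit, and C7, C7a, C3a are the alpha, carbonyl and alpha' carbons of a ketone whose oxygen is already O1 of dihydrofuran ring B, so only C-acylation can close a six-membered ring.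
3. Diene 17 comes from the dianion of 5-methylhexane-2,4-dione 12 and (S)-epoxide 11 (from (S)-glycerate acetonide 6), by cyclodehydration (ring B) and gamma-silylation.
4. Ring B is formed first and ring A second; the only stereocentre (C2, S) is bought with 6 and its C–O bond is never broken.

Key step: step 12

Remark: the target is one enol tautomer of a cyclic beta-triketone; the tautomers interconvert, so the exocyclic enol geometry is taken as that of the hydrogen-bonded thermodynamic form and is not controlled separately.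

**Step 1**
Reactants: 1 dimethyl malonate; 2 1-bromo-3-methylbut-2-ene (prenyl bromide)
Product: 3 dimethyl 2,2-bis(3-methylbut-2-enyl)malonate
Conditions: NaH (2.2 equiv.), THF/DMF, 0 °C; 2 (2.2 equiv. in all), 0 °C to rt
Reagents that add atoms: 1-bromo-3-methylbut-2-ene (second equivalent of 2), CC(C)=CCBr
Why: Malonic ester synthesis, two successive SN2 C-alkylations of the malonate enolate at the primary allylic carbon of 2, so that two equivalents of 2 are consumed and each delivers one prenyl group.

**Step 2**
Reactants: 3 dimethyl 2,2-bis(3-methylbut-2-enyl)malonate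
Product: 4 dipotassium 2,2-bis(3-methylbut-2-enyl)malonate
Conditions: KOH (2.05 equiv.), MeOH/H2O, reflux; evaporate, toluene azeotrope, dry in vacuo
Reagents that add atoms: potassium hydroxide (two equivalents), [K+].[OH-]
Why: Saponification of both esters; isolating the dry dipotassium salt avoids the free disubstituted malonic acid (decarboxylation) and allows an HCl-free chlorination.

**Step 3**
Reactants: 4 dipotassium 2,2-bis(3-methylbut-2-enyl)malonate
Product: 5 2,2-bis(3-methylbut-2-enyl)malonyl dichloride
Conditions: (COCl)2 (2.3 equiv.), cat. DMF, CH2Cl2, 0 °C to rt; filter under argon, concentrate, use crude at once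
Reagents that add atoms: oxalyl chloride (two equivalents), O=C(Cl)C(Cl)=O
Why: Acid chloride formation from a carboxylate salt under chloroiminium (Vilsmeier-type) catalysis gives only KCl, CO and CO2, so no HCl can add to the trisubstituted alkenes, and the quaternary alpha-carbon rules out ketene formation.

**Step 4**
Reactants: 6 methyl (4S)-2,2-dimethyl-1,3-dioxolane-4-carboxylate
Product: 7 2-[(4S)-2,2-dimethyl-1,3-dioxolan-4-yl]propan-2-ol
Conditions: MeMgBr (3 equiv.), THF, 0 °C to rt; aq. NH4Cl
Reagents that add atoms: methylmagnesium bromide (two methyl groups are delivered), C[Mg]Br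
Why: Double Grignard addition to the ester gives the tertiary alcohol; addition outruns enolisation of the alpha-alkoxy ester, so the stereocentre (S) should be kept.

**Step 5**
Reactants: 7 2-[(4S)-2,2-dimethyl-1,3-dioxolan-4-yl]propan-2-ol
Product: 8 tert-butyl{2-[(4S)-2,2-dimethyl-1,3-dioxolan-4-yl]propan-2-yloxy}dimethylsilane
Conditions: TBSOTf, 2,6-lutidine, CH2Cl2, 0 °C to rt
Reagents that add atoms: tert-butyldimethylsilyl triflate, CC(C)(C)[Si](C)(C)OS(=O)(=O)C(F)(F)F
Why: Silylation of a hindered tertiary alcohol needs the silyl triflate; 2,6-lutidine takes up the triflic acid so the acetonide is kept.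

**Step 6**
Reactants: 8 tert-butyl{2-[(4S)-2,2-dimethyl-1,3-dioxolan-4-yl]propan-2-yloxy}dimethylsilane
Product: 9 (2S)-3-(tert-butyldimethylsilyloxy)-3-methylbutane-1,2-diol
Conditions: AcOH/H2O/THF, 40 °C
Reagents that add atoms: none
Why: Acid-catalysed acetal hydrolysis of the terminal acetonide; the hindered tertiary TBS ether hydrolyses far more slowly under these mild conditions.

**Step 7**
Reactants: 9 (2S)-3-(tert-butyldimethylsilyloxy)-3-methylbutane-1,2-diol
Product: 10 (2S)-3-(tert-butyldimethylsilyloxy)-2-hydroxy-3-methylbutyl 4-methylbenzenesulfonate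
Conditions: TsCl (1.05 equiv.), Et3N, cat. Bu2SnO, CH2Cl2, 0 °C to rt
Reagents that add atoms: 4-toluenesulfonyl chloride, Cc1ccc(cc1)S(=O)(=O)Cl
Why: Tin-acetal-catalysed regioselective sulfonylation of the primary hydroxyl of a 1,2-diol; the secondary hydroxyl next to the quaternary carbon is much more hindered.

**Step 8**
Reactants: 10 (2S)-3-(tert-butyldimethylsilyloxy)-2-hydroxy-3-methylbutyl 4-methylbenzenesulfonate
Product: 11 tert-butyldimethyl{2-[(2S)-oxiran-2-yl]propan-2-yloxy}silane
Conditions: K2CO3, MeOH, 0 °C to rt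
Reagents that add atoms: none
Why: Intramolecular Williamson etherification (3-exo-tet) of the secondary alkoxide onto the primary tosylate; the C–O bond at the stereocentre is not broken, so (S) is retained.

**Step 9**
Reactants: 12 5-methylhexane-2,4-dione; 11 tert-butyldimethyl{2-[(2S)-oxiran-2-yl]propan-2-yloxy}silane
Product: 14 (8S)-9-(tert-butyldimethylsilyloxy)-8-hydroxy-2,9-dimethyldecane-3,5-dione, via dilithium diketone dianion 13 (not isolated)
Conditions: 12 (1.3 equiv.), LiN(i-Pr)2 (2.1 equiv. per 12), THF, −78 to 0 °C; 11, −78 °C to rt; AcOH quench at −78 °C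
Reagents that add atoms: none
Why: 1,3-Diketone dianion alkylation: the second deprotonation occurs at the methyl group and not at the isopropyl methine, and the terminal carbanion opens the epoxide by SN2 at its CH2, leaving the carbinol stereocentre (S) untouched.

**Step 10**
Reactants: 14 (8S)-9-(tert-butyldimethylsilyloxy)-8-hydroxy-2,9-dimethyldecane-3,5-dione
Product: 16 (1E)-1-[(5S)-5-[2-(tert-butyldimethylsilyloxy)propan-2-yl]oxolan-2-ylidene]-3-methylbutan-2-one, via cyclic hemiketal 15 (not isolated)
Conditions: cat. TFA, CH2Cl2, 4 Å molecular sieves, rt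
Reagents that add atoms: none
Why: Acid-catalysed cyclodehydration: the secondary hydroxyl adds 5-exo-trig to the C5 carbonyl (the C3 carbonyl would need a seven-membered ring) and loss of water gives the conjugated exocyclic vinylogous ester, a known route to 2-alkylideneoxolanes; alkene geometry is of no consequence later.

**Step 11**
Reactants: 16 (1E)-1-[(5S)-5-[2-(tert-butyldimethylsilyloxy)propan-2-yl]oxolan-2-ylidene]-3-methylbutan-2-one
Product: 17 tert-butyldimethyl{2-[(2S)-5-[(1Z)-3-methyl-2-(trimethylsilyloxy)but-1-enyl]-2,3-dihydrofuran-2-yl]propan-2-yloxy}silane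
Conditions: TMSOTf (1.2 equiv.), Et3N (2 equiv.), CH2Cl2, 0 °C to rt; evaporate, extract into pentane, filter, use at once
Reagents that add atoms: trimethylsilyl triflate, C[Si](C)(C)OS(=O)(=O)C(F)(F)F
Why: Soft enolisation of a vinylogous ester: O-silylation gives a 1-silyloxy-3-alkoxyallyl cation, from which Et3N should remove the accessible ring proton at oxolane C3 (gamma position) rather than the hindered isopropyl methine, giving the planar 1-alkoxy-3-silyloxy-1,3-diene instead of a twisted tetrasubstituted enol ether.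

**Step 12**
Reactants: 5 2,2-bis(3-methylbut-2-enyl)malonyl dichloride; 17 tert-butyldimethyl{2-[(2S)-5-[(1Z)-3-methyl-2-(trimethylsilyloxy)but-1-enyl]-2,3-dihydrofuran-2-yl]propan-2-yloxy}silane
Product: 19 O-TBS garcinielliptone HD (the tertiary TBS ether of 20), via keto acid chloride 18 (not isolated)
Conditions: slow addition of 17 to 5 (1.1 equiv.), TMSOTf (10 mol%), 2,6-di-tert-butylpyridine (20 mol%), CH2Cl2 (0.01 M), −78 to 0 °C; then Et3N (3 equiv.), DMAP (10 mol%), 0 °C to rt; aq. NaH2PO4
Reagents that add atoms: none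
Why: Proposed new method: the diene terminus of 17 (dihydrofuran C4, the future C3a) should attack one TMSOTf-activated acyl chloride with loss of TMSCl to give 18, after which the amine enolises the doubly activated ring C–H and the dienolate attacks the second acyl chloride (DMAP as acyl-transfer catalyst) through the carbon next to the isobutyryl carbonyl (the future C7). The closest known reaction types are the alpha,alpha'-bis-C-acylation of ketone enol ethers with malonyl dichlorides (Effenberger-type), the terminal C-acylation of 1-alkoxy-3-silyloxy-1,3-dienes by acid chlorides (vinylogous Mukaiyama acylation), and Dieckmann-type closure to cyclic beta-triketones. Ring A is closed by a 6-(enolendo)-exo-trig acyl substitution onto the preformed ring B, which is not made in this step. No stereocentre is created: C2 (S) is remote and untouched, and the exocyclic enol should settle as the hydrogen-bonded thermodynamic tautomer. The step needs C- rather than O-acylation at the two carbons flanking C7a: the ether-locked O1 leaves only four- or eight-membered O-closures, 5 has no alpha-hydrogen and cannot form a ketene, and the gem-diprenyl group and high dilution favour cyclisation over oligomerisation. The strongly acidic beta-triketone enol of 19 is the thermodynamic sink, to which any O-acylated material should be returned by DMAP-mediated acyl transfer.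

**Step 13**
Reactants: 19 O-TBS garcinielliptone HD
Product: 20 garcinielliptone HD
Conditions: HF·pyridine, THF/pyridine, 0 °C to rt, polypropylene vessel
Reagents that add atoms: none
Why: Fluoride-driven Si–O cleavage of the tertiary silyl ether under buffered conditions that the prenyl alkenes and the enolised triketone should tolerate; the stereocentre is not involved.

**Compound list**
1 | dimethyl malonate | COC(=O)CC(=O)OC | starting material
2 | 1-bromo-3-methylbut-2-ene (prenyl bromide) | CC(C)=CCBr | starting material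
3 | dimethyl 2,2-bis(3-methylbut-2-enyl)malonate | COC(=O)C(CC=C(C)C)(CC=C(C)C)C(=O)OC | intermediate
4 | dipotassium 2,2-bis(3-methylbut-2-enyl)malonate | [K+].[K+].CC(C)=CCC(CC=C(C)C)(C([O-])=O)C([O-])=O | intermediate
5 | 2,2-bis(3-methylbut-2-enyl)malonyl dichloride | CC(C)=CCC(CC=C(C)C)(C(Cl)=O)C(Cl)=O | intermediate
6 | methyl (4S)-2,2-dimethyl-1,3-dioxolane-4-carboxylate | COC(=O)[C@@H]1COC(C)(C)O1 | starting material
7 | 2-[(4S)-2,2-dimethyl-1,3-dioxolan-4-yl]propan-2-ol | CC(C)(O)[C@@H]1COC(C)(C)O1 | intermediate
8 | tert-butyl{2-[(4S)-2,2-dimethyl-1,3-dioxolan-4-yl]propan-2-yloxy}dimethylsilane | CC(C)(O[Si](C)(C)C(C)(C)C)[C@@H]1COC(C)(C)O1 | intermediate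
9 | (2S)-3-(tert-butyldimethylsilyloxy)-3-methylbutane-1,2-diol | CC(C)(O[Si](C)(C)C(C)(C)C)[C@@H](O)CO | intermediate
10 | (2S)-3-(tert-butyldimethylsilyloxy)-2-hydroxy-3-methylbutyl 4-methylbenzenesulfonate | Cc1ccc(cc1)S(=O)(=O)OC[C@H](O)C(C)(C)O[Si](C)(C)C(C)(C)C | intermediate
11 | tert-butyldimethyl{2-[(2S)-oxiran-2-yl]propan-2-yloxy}silane | CC(C)(O[Si](C)(C)C(C)(C)C)[C@@H]1CO1 | intermediate
12 | 5-methylhexane-2,4-dione | CC(C)C(=O)CC(C)=O | starting material
13 | dilithium 5-methylhexa-1,3-diene-2,4-diolate (dianion of 12) | [Li+].[Li+].CC(C)C([O-])=CC([O-])=C | intermediate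
14 | (8S)-9-(tert-butyldimethylsilyloxy)-8-hydroxy-2,9-dimethyldecane-3,5-dione | CC(C)C(=O)CC(=O)CC[C@H](O)C(C)(C)O[Si](C)(C)C(C)(C)C | intermediate
15 | 1-[(5S)-5-[2-(tert-butyldimethylsilyloxy)propan-2-yl]-2-hydroxyoxolan-2-yl]-3-methylbutan-2-one (both hemiketal epimers) | CC(C)C(=O)CC1(O)CC[C@@H](C(C)(C)O[Si](C)(C)C(C)(C)C)O1 | intermediate
16 | (1E)-1-[(5S)-5-[2-(tert-butyldimethylsilyloxy)propan-2-yl]oxolan-2-ylidene]-3-methylbutan-2-one | CC(C)C(=O)/C=C1\CC[C@@H](C(C)(C)O[Si](C)(C)C(C)(C)C)O1 | intermediate
17 | tert-butyldimethyl{2-[(2S)-5-[(1Z)-3-methyl-2-(trimethylsilyloxy)but-1-enyl]-2,3-dihydrofuran-2-yl]propan-2-yloxy}silane | CC(C)/C(O[Si](C)(C)C)=C/C1=CC[C@@H](C(C)(C)O[Si](C)(C)C(C)(C)C)O1 | intermediate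
18 | 2-{[(5S)-5-[2-(tert-butyldimethylsilyloxy)propan-2-yl]-2-(3-methyl-2-oxobutylidene)oxolan-3-yl]carbonyl}-5-methyl-2-(3-methylbut-2-enyl)hex-4-enoyl chloride (C3 epimers and enol tautomers) | CC(C)C(=O)C=C1O[C@H](C(C)(C)O[Si](C)(C)C(C)(C)C)CC1C(=O)C(CC=C(C)C)(CC=C(C)C)C(Cl)=O | intermediate
19 | O-TBS garcinielliptone HD: (2S,7Z)-2-[2-(tert-butyldimethylsilyloxy)propan-2-yl]-7-(1-hydroxy-2-methylpropylidene)-5,5-bis(3-methylbut-2-enyl)-2,3-dihydro-1-benzofuran-4,6(5H,7H)-dione | CC(C)=CCC1(CC=C(C)C)C(=O)C2=C(O[C@H](C(C)(C)O[Si](C)(C)C(C)(C)C)C2)/C(=C(/O)C(C)C)C1=O | intermediate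
20 | garcinielliptone HD: (2S,7Z)-7-(1-hydroxy-2-methylpropylidene)-2-(2-hydroxypropan-2-yl)-5,5-bis(3-methylbut-2-enyl)-2,3-dihydro-1-benzofuran-4,6(5H,7H)-dione | CC(C)=CCC1(CC=C(C)C)C(=O)C2=C(O[C@H](C(C)(C)O)C2)/C(=C(/O)C(C)C)C1=O | target

**Step count**
Total: 13 steps. Longest linear sequence: 10 steps (6 to 20, steps 4–13).

**Steps most likely to fail**

Step 12 (proposed new method). What may go wrong is acylation at oxygen or intermolecular oligomerisation in place of the second C-acylation, attack of the activated acyl chloride on the prenyl alkenes, or protodesilylation of 17 before it is acylated. The fallback uses known reactions, sets out from 3 and 17 and comes back at 19; it forms the two bonds of ring A one at a time with a half-ester. Half-saponification of 3 (1.0 equiv. KOH, MeOH) should give potassium 2-(methoxycarbonyl)-5-methyl-2-(3-methylbut-2-enyl)hex-4-enoate F1. Oxalyl chloride with catalytic DMF on the dry salt should give methyl 2-(chlorocarbonyl)-5-methyl-2-(3-methylbut-2-enyl)hex-4-enoate F2. Vinylogous Mukaiyama acylation of 17 with F2 (cat. TMSOTf, CH2Cl2, −78 °C) at the diene terminus should give the keto ester methyl 2-{[(5S)-5-[2-(tert-butyldimethylsilyloxy)propan-2-yl]-2-(3-methyl-2-oxobutylidene)oxolan-3-yl]carbonyl}-5-methyl-2-(3-methylbut-2-enyl)hex-4-enoate F3. A Dieckmann condensation (KOt-Bu, THF/t-BuOH) through the carbon next to the isobutyryl group onto the single methyl ester should then close ring A to 19. With one acylating carbon present at a time, oligomerisation is excluded.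

Step 11. What may go wrong is enolisation toward the isopropyl methine, or formation of a mixture of dienol ethers, and hydrolysis of the labile diene on handling. The fallback sets out from 14 and comes back at 19; it needs no dienol ether because the two ring A bonds are made in the opposite order. Silylation of the secondary hydroxyl of 14 (TESCl, imidazole, DMF) should give (8S)-9-(tert-butyldimethylsilyloxy)-2,9-dimethyl-8-(triethylsilyloxy)decane-3,5-dione F4. Magnesium-mediated soft-enolisation C-acylation of the central diketone carbon (MgCl2, pyridine, CH2Cl2) with the acid chloride F2 described above should give the triketo ester methyl 2-[(6S)-7-(tert-butyldimethylsilyloxy)-7-methyl-2-(2-methylpropanoyl)-3-oxo-6-(triethylsilyloxy)octanoyl]-5-methyl-2-(3-methylbut-2-enyl)hex-4-enoate F5. Removal of the TES group with cyclodehydration (AcOH/THF/H2O, then cat. TFA, CH2Cl2) should close ring B and give methyl 2-{2-[(5S)-5-[2-(tert-butyldimethylsilyloxy)propan-2-yl]oxolan-2-ylidene]-4-methyl-3-oxopentanoyl}-5-methyl-2-(3-methylbut-2-enyl)hex-4-enoate F6. KOt-Bu in t-BuOH/THF should then close ring A by reversible enolisation at oxolane C3 and Claisen condensation onto the methyl ester. The acidic beta-triketone enolate of 19 is the only irreversible outcome.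

Step 9. What may go wrong is slow opening of the hindered epoxide with competing proton transfer and decay of the dianion, or base-induced silyl migration from the tertiary oxygen to the new secondary alkoxide. The fallback sets out from 11 and comes back at 14; it builds the diketone by Claisen acylation of a lactone instead of dianion alkylation. Opening of 11 with sodiomalonate (diethyl malonate, NaOEt, EtOH, reflux) with lactonisation in the flask should give ethyl (5S)-5-[2-(tert-butyldimethylsilyloxy)propan-2-yl]-2-oxooxolane-3-carboxylate F7. Krapcho dealkoxycarbonylation (LiCl, wet DMSO, 140 °C) should give (5S)-5-[2-(tert-butyldimethylsilyloxy)propan-2-yl]oxolan-2-one F8. Acylation of the kinetic lithium enolate of 3-methylbutan-2-one (LiN(i-Pr)2, THF, −78 °C, 2.2 equiv.) with F8 should open the lactone and give 14.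

**Further compounds**
F1 | step 12 | potassium 2-(methoxycarbonyl)-5-methyl-2-(3-methylbut-2-enyl)hex-4-enoate | COC(=O)C(CC=C(C)C)(CC=C(C)C)C(=O)[O-].[K+]
F2 | step 12 | methyl 2-(chlorocarbonyl)-5-methyl-2-(3-methylbut-2-enyl)hex-4-enoate | COC(=O)C(CC=C(C)C)(CC=C(C)C)C(Cl)=O
F3 | step 12 | methyl 2-{[(5S)-5-[2-(tert-butyldimethylsilyloxy)propan-2-yl]-2-(3-methyl-2-oxobutylidene)oxolan-3-yl]carbonyl}-5-methyl-2-(3-methylbut-2-enyl)hex-4-enoate | CC(C)C(=O)C=C1O[C@H](C(C)(C)O[Si](C)(C)C(C)(C)C)CC1C(=O)C(CC=C(C)C)(CC=C(C)C)C(=O)OC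
F4 | step 11 | (8S)-9-(tert-butyldimethylsilyloxy)-2,9-dimethyl-8-(triethylsilyloxy)decane-3,5-dione | CC(C)C(=O)CC(=O)CC[C@H](O[Si](CC)(CC)CC)C(C)(C)O[Si](C)(C)C(C)(C)C
F5 | step 11 | methyl 2-[(6S)-7-(tert-butyldimethylsilyloxy)-7-methyl-2-(2-methylpropanoyl)-3-oxo-6-(triethylsilyloxy)octanoyl]-5-methyl-2-(3-methylbut-2-enyl)hex-4-enoate | CC(C)C(=O)C(C(=O)C(CC=C(C)C)(CC=C(C)C)C(=O)OC)C(=O)CC[C@H](O[Si](CC)(CC)CC)C(C)(C)O[Si](C)(C)C(C)(C)C
F6 | step 11 | methyl 2-{2-[(5S)-5-[2-(tert-butyldimethylsilyloxy)propan-2-yl]oxolan-2-ylidene]-4-methyl-3-oxopentanoyl}-5-methyl-2-(3-methylbut-2-enyl)hex-4-enoate | CC(C)C(=O)C(C(=O)C(CC=C(C)C)(CC=C(C)C)C(=O)OC)=C1CC[C@@H](C(C)(C)O[Si](C)(C)C(C)(C)C)O1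
F7 | step 9 | ethyl (5S)-5-[2-(tert-butyldimethylsilyloxy)propan-2-yl]-2-oxooxolane-3-carboxylate | CCOC(=O)C1C[C@@H](C(C)(C)O[Si](C)(C)C(C)(C)C)OC1=O
F8 | step 9 | (5S)-5-[2-(tert-butyldimethylsilyloxy)propan-2-yl]oxolan-2-one | O=C1CC[C@@H](C(C)(C)O[Si](C)(C)C(C)(C)C)O1
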